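The eta run at 62 °C and 0.12 M gave me a slow flask, and the epsilon run at 112 °C and 0.17 M gave me a fast one.

- eta (time / h: target / %): 1.50: 0.1; 4.00: 0.2; 8.00: 0.7; 12.0: 1.4; 20.0: 3.2; 25.0: 3.3
- epsilon (time / min: target / %): 8.00: 1.9; 20.0: 4.1; 40.0: 5.7; 60.0: 7.8; 90.0: 8.5; 120: 9.7

(readings scatter by 0.5 percentage points)

| flask | substrate | first nucleophile | second nucleophile | temperature | remark | time |
|---|---|---|---|---|---|---|
| eta | 0.12 M | 0.90 equiv | 0.60 equiv | 62 °C | run made earlier |  |
| epsilon | 0.17 M | 0.90 equiv | 0.60 equiv | 112 °C | run made earlier |  |
| east | 0.23 M | 0.900 equiv | 0.600 equiv | 100 °C |  | 6.0 h |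
| south-west | 0.23 M | 0.900 equiv | 0.600 equiv | 130 °C |  | 6.0 h |
| south | 0.23 M | 0.900 equiv | 0.600 equiv | 70 °C |  | 6.0 h |
| south-east | 0.23 M | 0.900 equiv | 0.600 equiv | 40 °C |  | 6.0 h |

- the flask with the highest amount of target, in percent of the substrate charged ("all alike" if they lie within 1.5 percentage points) (east / south-west / south / south-east / all alike)
- final target, as a percentage of the substrate charged, in east
- final target, as a percentage of the substrate charged, in south-west
- final target, as a percentage of the substrate charged, in south
- final target, as a percentage of the substrate charged, in south-east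

- what was read earlier has a scatter of 0.5 percentage points, one standard deviation

I count everything as a fraction of the substrate charged, and I assumed that a rate so counted does not depend on the concentration. In the first instants of eta little could be told: the reading was 0.1% at 1.50 h, with a scatter of 0.5 percentage points. I replaced the whole curve by its mean, which was 0.00132 h⁻¹ over 25.0 h. The middle stretch, from 8.00 h to 20.0 h, ran at 0.00208 h⁻¹, faster than the mean, but that rate rests on two readings with that same scatter, so I read no bend in it and kept the mean.

Epsilon showed a curve that bends. Its first 20.0 min gave 0.123 h⁻¹, but from 60.0 min to 120 min the gain fell to 0.0190 h⁻¹, slower than at the start. The early rate held to 120 min gives 24.6%, and the reading was 9.7%. So in epsilon a straight line served early and then failed. The target readings did not tell me what bends the curve.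

The rise in temperature that doubles the mean rate of target, my doubling step, came to 7.64 K from these two rates. Rate times 6.0 h then gave me a straight-line yield for each flask. South got 1.64% and south-east 0.108%. Both lie below the last epsilon reading, so I kept them as my own reckoning. East got 24.9%, above that reading. South-west got 378%, more than the charge. Epsilon had already fallen below its line, so I did not rank those two flasks by mine.

The forecast differed from my line: it named south-west, with 12% in east, 18% in south-west, 3.5% in south and 0.2% in south-east, adding of south-west “though this is uncertain because over-reaction is possible”.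

The simulation put east highest, at 14.9%, with south-west at 7.77%, south at 2.07% and south-east at 0.0393%.

    substrate → intermediate (k = 0.183 h⁻¹, Ea = 117 kJ mol⁻¹)
    first nucleophile + intermediate → target (k = 111 L mol⁻¹ h⁻¹, Ea = 57.0 kJ mol⁻¹)
    second nucleophile + intermediate → other capture product (k = 86.7 L mol⁻¹ h⁻¹, Ea = 52.0 kJ mol⁻¹)
    intermediate → solvolysis product (k = 27.5 h⁻¹, Ea = 113 kJ mol⁻¹)
    first nucleophile → decomposed reagent (k = 0.257 h⁻¹, Ea = 107 kJ mol⁻¹)
    intermediate → side product (k = 0.339 h⁻¹, Ea = 117 kJ mol⁻¹)
    (constants at 100 °C)

The doubling step of 7.64 K had put south at 1.64% against 2.07%, and south-east at 0.108% against 0.0393%, which is 2.75 times the flask. In south-east at 3.00 h, the half-life of substrate by its step into intermediate was 220 d, and that of intermediate by capture with first nucleophile was 1.0 h, far shorter. The step out of substrate is thus the rate-limiting step of south-east, where intermediate stood at 0.0112% after 6.00 h.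

All runs come from a simulation with constants of no real substance; noise was put on by code.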